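A direct plan would relay chirality from methyl (R)-lactate: Mitsunobu etherification of a protected dihydroconiferyl phenol, half-reduction/Wittig homologation and aryl Grignard addition would give the aryl allyl ether A1, an aromatic Claisen rearrangement the ortho-allyl phenol A2, and ozonolysis/reduction (diol A3) followed by acid-mediated SN1 cycloetherification the dihydrofuran. Its weakest steps would be:
- the Claisen rearrangement near 185 °C, because the substrate carries an ionisable benzylic carbinol and the chirality transfer depends on a single chair transition state;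
- the half-reduction, because it passes through an epimerisable α-aryloxy aldehyde;
- the ring closure, because its trans selectivity rests on a p-silyloxybenzyl cation.

The ozonolysis would also cut off two carbons that were installed only for the relay.

The route would rest on cutting the C2–C3 bond of the dihydrofuran. C2 is a benzylic ether carbon (bonded to O1 and the guaiacyl ring) and C3 is bonded to aromatic C3a and to C9 at the carboxyl level: this is the pattern left when an aryl(alkoxycarbonyl)carbene inserts into the benzylic C–H bond of an ortho benzyl ether. In one operation the five-membered ring would be closed through a C–C bond and both stereocentres created from an achiral diazo ester, itself assembled from an iodophenol, a benzyl alcohol and ethyl diazoacetate. No sigmatropic relay, α-aryloxy aldehyde, ozonolysis or benzylic cation would be involved, and no carbon would be discarded.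

Key step: step 6

Assumption: Rh2(S-PTTL)4 is taken to select the benzylic hydrogen whose replacement gives (2R); if the opposite sense were found, its enantiomer Rh2(R-PTTL)4 would be used.

Abbreviations: TBS = tert-butyldimethylsilyl; NIS = N-iodosuccinimide; DIAD = diisopropyl azodicarboxylate; DBU = 1,8-diazabicyclo[5.4.0]undec-7-ene.

Step 1
Reactants: 1 4-(3-hydroxypropyl)-2-methoxyphenol (dihydroconiferyl alcohol)
Product: 2 4-(3-hydroxypropyl)-2-iodo-6-methoxyphenol
Conditions: NIS (1.0 equiv), p-TsOH·H2O (10 mol %), MeCN, 0 °C → rt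
Reagents that add atoms: N-iodosuccinimide, O=C1CCC(=O)N1I
Why: Electrophilic aromatic iodination (SEAr) directed by the phenol: its para position carries the side chain and one ortho position the methoxy group, so iodine should enter only at the remaining ortho carbon, the future C3a.

Step 2
Reactants: 2 4-(3-hydroxypropyl)-2-iodo-6-methoxyphenol
Product: 3 4-[3-(TBS-oxy)propyl]-2-iodo-6-methoxyphenol
Conditions: TBSCl (1.05 equiv), imidazole (2 equiv), CH2Cl2, 0 °C
Reagents that add atoms: tert-butyl(chloro)dimethylsilane, CC(C)(C)[Si](C)(C)Cl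
Why: Chemoselective silylation, because the unhindered primary alcohol reacts with the silyl chloride much faster than the phenol, which is flanked by iodine and methoxy.

Step 3
Reactants: 4 4-formyl-2-methoxyphenyl 2-methylpropanoate (vanillin isobutyrate)
Product: 5 4-(hydroxymethyl)-2-methoxyphenyl 2-methylpropanoate
Conditions: NaBH4 (0.5 equiv), THF/EtOH 4:1, 0 °C; aq. NH4Cl
Reagents that add atoms: none
Why: Borohydride reduction of the aldehyde, which at 0 °C is much faster than attack on the aryl ester; the ester is kept because it masks the phenol up to step 7 without a separate deprotection.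

Step 4
Reactants: 3 4-[3-(TBS-oxy)propyl]-2-iodo-6-methoxyphenol; 5 4-(hydroxymethyl)-2-methoxyphenyl 2-methylpropanoate
Product: 6 4-({4-[3-(TBS-oxy)propyl]-2-iodo-6-methoxyphenoxy}methyl)-2-methoxyphenyl 2-methylpropanoate
Conditions: PPh3 (1.3 equiv), DIAD (1.3 equiv), THF, 0 °C → rt
Reagents that add atoms: none
Why: Mitsunobu etherification in which the acidic ortho-iodophenol is the pronucleophile and displaces the activated primary benzylic alcohol by SN2; this joins the two aromatic halves through the future O1–C2 bond under neutral conditions that spare the aryl ester and the silyl ether.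

Step 5
Reactants: 6 4-({4-[3-(TBS-oxy)propyl]-2-iodo-6-methoxyphenoxy}methyl)-2-methoxyphenyl 2-methylpropanoate; 7 ethyl diazoacetate
Product: 8 ethyl 2-[5-[3-(TBS-oxy)propyl]-3-methoxy-2-({3-methoxy-4-[(2-methylpropanoyl)oxy]phenyl}methoxy)phenyl]-2-diazoacetate
Conditions: Pd(PPh3)4 (5 mol %), Ag2CO3 (0.5 equiv), Et3N (1.3 equiv), toluene, rt
Reagents that add atoms: none
Why: Palladium-catalysed cross-coupling of an aryl iodide with the C–H bond of ethyl diazoacetate (oxidative addition to zerovalent palladium, base- and silver-assisted palladation of the diazo carbon, reductive elimination), which installs the aryl diazoacetate with the diazo group intact.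

Step 6
Reactants: 8 ethyl 2-[5-[3-(TBS-oxy)propyl]-3-methoxy-2-({3-methoxy-4-[(2-methylpropanoyl)oxy]phenyl}methoxy)phenyl]-2-diazoacetate
Product: 10 ethyl (2R,3R)-5-[3-(TBS-oxy)propyl]-7-methoxy-2-{3-methoxy-4-[(2-methylpropanoyl)oxy]phenyl}-2,3-dihydro-1-benzofuran-3-carboxylate, via cis ester 9 (not isolated)
Conditions: Rh2(S-PTTL)4 (dirhodium tetrakis[N-phthaloyl-(S)-tert-leucinate], 2 mol %), toluene, −60 °C, slow addition of 8; then DBU (1 equiv), rt → 40 °C
Reagents that add atoms: none
Why: The dirhodium tetracarboxylate should decompose the aryldiazoacetate to a donor/acceptor rhodium carbene that inserts into the benzylic C–H bond of the ortho benzyl ether through a concerted, asynchronous three-centre transition state with hydride-transfer character (loss of N2, then C–H insertion); the closest known reaction type is the enantioselective intramolecular carbene C–H insertion of 2-(benzyloxy)aryl diazoacetates to cis-2-aryl-2,3-dihydrobenzofuran-3-carboxylates. The dihydrofuran ring is closed by formation of the C2–C3 bond in a 1,5-insertion (five-membered cyclic transition state), the activated C–H bond lying five atoms from the carbene carbon. C2 is set by the chiral N-phthaloyl-tert-leucinate ligands, which differentiate the two enantiotopic benzylic hydrogens; C3 is formed cis under kinetic control (9) and is then equilibrated by DBU through the ester enolate to the thermodynamically preferred 2,3-trans ester 10, while C2 is not touched. The step needs insertion to win over carbene dimerisation, oxonium ylide formation and attack on the aromatic rings: the ether oxygen and the aryl group activate the inserting C–H bond, the donor/acceptor carbene is selective, and slow addition at low temperature keeps the diazo concentration low. The aryl ester keeps the phenol masked, and the silyl ether and the methoxy groups offer no activated C–H bond within reach of the carbene.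

Step 7
Reactants: 10 ethyl (2R,3R)-5-[3-(TBS-oxy)propyl]-7-methoxy-2-{3-methoxy-4-[(2-methylpropanoyl)oxy]phenyl}-2,3-dihydro-1-benzofuran-3-carboxylate
Product: 11 4-{(2R,3S)-5-[3-(TBS-oxy)propyl]-3-(hydroxymethyl)-7-methoxy-2,3-dihydro-1-benzofuran-2-yl}-2-methoxyphenol
Conditions: LiAlH4 (3 equiv), THF, 0 °C; aq. potassium sodium tartrate
Reagents that add atoms: none
Why: Hydride reduction of the ethyl ester to the primary alcohol with simultaneous reductive cleavage of the aryl isobutyrate; neither stereocentre is touched (the change of the C3 descriptor from R to S is only a priority change), and the silyl ether survives.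

Step 8
Reactants: 11 4-{(2R,3S)-5-[3-(TBS-oxy)propyl]-3-(hydroxymethyl)-7-methoxy-2,3-dihydro-1-benzofuran-2-yl}-2-methoxyphenol; 12 (2E)-3-(4-hydroxyphenyl)prop-2-enoic acid (p-coumaric acid)
Product: 13 {(2R,3S)-5-[3-(TBS-oxy)propyl]-2-(4-hydroxy-3-methoxyphenyl)-7-methoxy-2,3-dihydro-1-benzofuran-3-yl}methyl (2E)-3-(4-hydroxyphenyl)prop-2-enoate
Conditions: PPh3 (1.5 equiv), DIAD (1.5 equiv), 12 (1.5 equiv), THF, 0 °C → rt
Reagents that add atoms: none
Why: Mitsunobu esterification, in which the carboxylic acid (pKa about 4.5) is the only pronucleophile acidic enough to be engaged efficiently, so the primary CH2OH is acylated while both phenols stay free; the reacting carbon is a CH2 group and no stereocentre is involved.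

Step 9
Reactants: 13 {(2R,3S)-5-[3-(TBS-oxy)propyl]-2-(4-hydroxy-3-methoxyphenyl)-7-methoxy-2,3-dihydro-1-benzofuran-3-yl}methyl (2E)-3-(4-hydroxyphenyl)prop-2-enoate
Product: 14 [(2R,3S)-2-(4-hydroxy-3-methoxyphenyl)-5-(3-hydroxypropyl)-7-methoxy-2,3-dihydro-1-benzofuran-3-yl]methyl (2E)-3-(4-hydroxyphenyl)prop-2-enoate (CNP0202924.1)
Conditions: HF·pyridine, pyridine, THF, 0 °C → rt
Reagents that add atoms: none
Why: Fluoride-mediated cleavage of the primary silyl ether under buffered, non-basic conditions that leave the cinnamate ester, the phenols and the p-hydroxybenzyl ether linkage of the dihydrofuran intact.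

## Compound list

1 | 4-(3-hydroxypropyl)-2-methoxyphenol | COc1cc(CCCO)ccc1O | starting material
2 | 4-(3-hydroxypropyl)-2-iodo-6-methoxyphenol | COc1cc(CCCO)cc(I)c1O | intermediate
3 | 4-{3-[(tert-butyldimethylsilyl)oxy]propyl}-2-iodo-6-methoxyphenol | COc1cc(CCCO[Si](C)(C)C(C)(C)C)cc(I)c1O | intermediate
4 | 4-formyl-2-methoxyphenyl 2-methylpropanoate | COc1cc(C=O)ccc1OC(=O)C(C)C | starting material
5 | 4-(hydroxymethyl)-2-methoxyphenyl 2-methylpropanoate | COc1cc(CO)ccc1OC(=O)C(C)C | intermediate
6 | 4-[(4-{3-[(tert-butyldimethylsilyl)oxy]propyl}-2-iodo-6-methoxyphenoxy)methyl]-2-methoxyphenyl 2-methylpropanoate | COc1cc(COc2c(I)cc(CCCO[Si](C)(C)C(C)(C)C)cc2OC)ccc1OC(=O)C(C)C | intermediate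
7 | ethyl diazoacetate | CCOC(=O)C=[N+]=[N-] | starting material
8 | ethyl 2-[5-{3-[(tert-butyldimethylsilyl)oxy]propyl}-3-methoxy-2-({3-methoxy-4-[(2-methylpropanoyl)oxy]phenyl}methoxy)phenyl]-2-diazoacetate | CCOC(=O)C(=[N+]=[N-])c1cc(CCCO[Si](C)(C)C(C)(C)C)cc(OC)c1OCc1ccc(OC(=O)C(C)C)c(OC)c1 | intermediate
9 | ethyl (2R,3S)-5-{3-[(tert-butyldimethylsilyl)oxy]propyl}-7-methoxy-2-{3-methoxy-4-[(2-methylpropanoyl)oxy]phenyl}-2,3-dihydro-1-benzofuran-3-carboxylate (2,3-cis) | COc1cc([C@@H]2Oc3c(OC)cc(CCCO[Si](C)(C)C(C)(C)C)cc3[C@@H]2C(=O)OCC)ccc1OC(=O)C(C)C | intermediate (not isolated)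
10 | ethyl (2R,3R)-5-{3-[(tert-butyldimethylsilyl)oxy]propyl}-7-methoxy-2-{3-methoxy-4-[(2-methylpropanoyl)oxy]phenyl}-2,3-dihydro-1-benzofuran-3-carboxylate (2,3-trans) | COc1cc([C@@H]2Oc3c(OC)cc(CCCO[Si](C)(C)C(C)(C)C)cc3[C@H]2C(=O)OCC)ccc1OC(=O)C(C)C | intermediate
11 | 4-[(2R,3S)-5-{3-[(tert-butyldimethylsilyl)oxy]propyl}-3-(hydroxymethyl)-7-methoxy-2,3-dihydro-1-benzofuran-2-yl]-2-methoxyphenol | COc1cc([C@@H]2Oc3c(OC)cc(CCCO[Si](C)(C)C(C)(C)C)cc3[C@H]2CO)ccc1O | intermediate
12 | (2E)-3-(4-hydroxyphenyl)prop-2-enoic acid | OC(=O)/C=C/c1ccc(O)cc1 | starting material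
13 | [(2R,3S)-5-{3-[(tert-butyldimethylsilyl)oxy]propyl}-2-(4-hydroxy-3-methoxyphenyl)-7-methoxy-2,3-dihydro-1-benzofuran-3-yl]methyl (2E)-3-(4-hydroxyphenyl)prop-2-enoate | COc1cc([C@@H]2Oc3c(OC)cc(CCCO[Si](C)(C)C(C)(C)C)cc3[C@H]2COC(=O)/C=C/c2ccc(O)cc2)ccc1O | intermediate
14 | [(2R,3S)-2-(4-hydroxy-3-methoxyphenyl)-5-(3-hydroxypropyl)-7-methoxy-2,3-dihydro-1-benzofuran-3-yl]methyl (2E)-3-(4-hydroxyphenyl)prop-2-enoate | COc1cc([C@@H]2Oc3c(OC)cc(CCCO)cc3[C@H]2COC(=O)/C=C/c2ccc(O)cc2)ccc1O | target

Total step count: 9. Longest linear sequence: 8 steps (steps 1, 2, 4, 5, 6, 7, 8, 9); step 3 is a one-step branch.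

Steps most likely to fail:

1. Step 6 (key step). What may go wrong: insufficient discrimination of the two enantiotopic benzylic hydrogens by the catalyst, or carbene dimerisation at the low temperature needed for selectivity. The fallback sets out from 8 and comes back at 10, and moves the stereochemical problem from catalyst control to a resolution. Decomposition of 8 with the achiral catalyst Rh2(OAc)4 (CH2Cl2, rt) should give the racemic cis ester, that is 9 together with its enantiomer, the (2S,3R)-cis ester F1. DBU equilibration should then give the racemic trans ester, that is 10 together with its enantiomer, the (2S,3S)-trans ester F2. Separation of the enantiomers by preparative chromatography on a chiral stationary phase would return to the route at 10.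

2. Step 5. What may go wrong: slow coupling at the hindered, electron-rich aryl iodide and loss of the diazo group through palladium carbene formation. The fallback sets out from 6 and comes back at 8. Negishi-type coupling of 6 with the Reformatsky reagent BrZnCH2CO2Et (Pd2(dba)3, XPhos, THF, 60 °C) would give the ethyl arylacetate F3, and Regitz diazo transfer (4-acetamidobenzenesulfonyl azide, DBU, MeCN) would convert it into 8.

3. Step 8. What may go wrong: alkylation of a free phenol or elimination at the β-branched carbinol instead of acylation. The fallback sets out from 11 and comes back at 13, and replaces the redox condensation by a protected acylation. Phenoxide-selective acetylation of 11 (Ac2O, aq. NaOH, 0 °C) would give the aryl acetate F4. Carbodiimide esterification of its primary alcohol with (2E)-3-(4-acetoxyphenyl)prop-2-enoic acid (EDC·HCl, DMAP, CH2Cl2) would give the diacetate F5. Selective hydrazinolysis of the two aryl acetates (hydrazine acetate, DMF, rt) would then give 13.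

Further compounds

F1 | step 6 | ethyl (2S,3R)-5-{3-[(tert-butyldimethylsilyl)oxy]propyl}-7-methoxy-2-{3-methoxy-4-[(2-methylpropanoyl)oxy]phenyl}-2,3-dihydro-1-benzofuran-3-carboxylate (enantiomer of 9) | COc1cc([C@H]2Oc3c(OC)cc(CCCO[Si](C)(C)C(C)(C)C)cc3[C@H]2C(=O)OCC)ccc1OC(=O)C(C)C
F2 | step 6 | ethyl (2S,3S)-5-{3-[(tert-butyldimethylsilyl)oxy]propyl}-7-methoxy-2-{3-methoxy-4-[(2-methylpropanoyl)oxy]phenyl}-2,3-dihydro-1-benzofuran-3-carboxylate (enantiomer of 10) | COc1cc([C@H]2Oc3c(OC)cc(CCCO[Si](C)(C)C(C)(C)C)cc3[C@@H]2C(=O)OCC)ccc1OC(=O)C(C)C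
F3 | step 5 | ethyl 2-[5-{3-[(tert-butyldimethylsilyl)oxy]propyl}-3-methoxy-2-({3-methoxy-4-[(2-methylpropanoyl)oxy]phenyl}methoxy)phenyl]acetate | CCOC(=O)Cc1cc(CCCO[Si](C)(C)C(C)(C)C)cc(OC)c1OCc1ccc(OC(=O)C(C)C)c(OC)c1
F4 | step 8 | 4-[(2R,3S)-5-{3-[(tert-butyldimethylsilyl)oxy]propyl}-3-(hydroxymethyl)-7-methoxy-2,3-dihydro-1-benzofuran-2-yl]-2-methoxyphenyl acetate | COc1cc([C@@H]2Oc3c(OC)cc(CCCO[Si](C)(C)C(C)(C)C)cc3[C@H]2CO)ccc1OC(C)=O
F5 | step 8 | [(2R,3S)-2-(4-acetoxy-3-methoxyphenyl)-5-{3-[(tert-butyldimethylsilyl)oxy]propyl}-7-methoxy-2,3-dihydro-1-benzofuran-3-yl]methyl (2E)-3-(4-acetoxyphenyl)prop-2-enoate | COc1cc([C@@H]2Oc3c(OC)cc(CCCO[Si](C)(C)C(C)(C)C)cc3[C@H]2COC(=O)/C=C/c2ccc(OC(C)=O)cc2)ccc1OC(C)=O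
A1 | direct plan | (1RS,2E,4S)-1-{4-[(tert-butyldimethylsilyl)oxy]-3-methoxyphenyl}-4-(4-{3-[(tert-butyldiphenylsilyl)oxy]propyl}-2-methoxyphenoxy)pent-2-en-1-ol | C[C@H](Oc1ccc(CCCO[Si](c2ccccc2)(c2ccccc2)C(C)(C)C)cc1OC)/C=C/C(O)c1ccc(O[Si](C)(C)C(C)(C)C)c(OC)c1
A2 | direct plan | (1RS,2R,3E)-2-(5-{3-[(tert-butyldiphenylsilyl)oxy]propyl}-2-hydroxy-3-methoxyphenyl)-1-{4-[(tert-butyldimethylsilyl)oxy]-3-methoxyphenyl}pent-3-en-1-ol | C/C=C/[C@H](c1cc(CCCO[Si](c2ccccc2)(c2ccccc2)C(C)(C)C)cc(OC)c1O)C(O)c1ccc(O[Si](C)(C)C(C)(C)C)c(OC)c1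
A3 | direct plan | (1RS,2S)-2-(5-{3-[(tert-butyldiphenylsilyl)oxy]propyl}-2-hydroxy-3-methoxyphenyl)-1-{4-[(tert-butyldimethylsilyl)oxy]-3-methoxyphenyl}propane-1,3-diol | OC[C@H](c1cc(CCCO[Si](c2ccccc2)(c2ccccc2)C(C)(C)C)cc(OC)c1O)C(O)c1ccc(O[Si](C)(C)C(C)(C)C)c(OC)c1
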